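**Strategy**

Everything rests on reading the second dihydrobenzofuran (O1', C2', C3', C3a', C7a') as a ring-contracted flavanone. The ring C carbon C3a' is bonded to C3' only because it has moved there from the former carbonyl carbon, which stays behind as a carboxyl group and is later traded for ring D. One oxidative 1,2-aryl shift on (R)-6-bromo-8-methoxy-2-(4-methoxyphenyl)chroman-4-one forms C3'–C3a', contracts the pyranone and places the carboxyl trans to ring E. The bromine marks C5' for decarboxylative union with a second, oppositely configured dihydrobenzofuran acid made the same way. The Z-styryl arm is attached last, after the methyl ethers have been exchanged for silyl ethers.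

Key step: step 4

Labels: unprimed locants (O1, C2, C3, C3a, C4–C7, C7a) belong to the styryl-bearing dihydrobenzofuran (benzo ring A, ring B on C2, ring F on the alkene). Primed locants belong to the second dihydrobenzofuran (benzo ring C, ring E on C2', ring D on C3'). Flavanones carry chromanone locants (O1, C2, C3, C4, C4a, C5–C8, C8a).

Assumption: (S)-t-BuPyOx is taken to deliver the 2R flavanone and (R)-t-BuPyOx the 2S flavanone, by analogy with the sense of addition to cyclic enones; if the sense is the reverse, the two ligands are exchanged.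

Design remark: the halogen at C6 of the flavanone is bromine, so that this carbon can itself be the electrophile in the union. The two decarboxylative arylations are ordered so that each meets only one aryl bromide. The Z-alkene is made only after the last photocatalytic and Lewis-acid steps.

**Route**

Step 1
Reactants: 1 1-(2-hydroxy-3-methoxyphenyl)ethan-1-one
Product: 2 1-(5-bromo-2-hydroxy-3-methoxyphenyl)ethan-1-one
Conditions: NBS (1.05 equiv), MeCN, 0 °C to rt
Reagents that add atoms: N-bromosuccinimide, O=C1CCC(=O)N1Br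
Why: Electrophilic aromatic bromination, in which the phenol directs bromine to its only free para position (C5), a site the meta-directing acetyl group also favours.

Step 2
Reactants: 2 1-(5-bromo-2-hydroxy-3-methoxyphenyl)ethan-1-one
Product: 4 6-bromo-8-methoxy-4H-chromen-4-one, via enaminone 3 (not isolated)
Conditions: Me2NCH(OMe)2, toluene, 100 °C; then AcOH, 100 °C
Reagents that add atoms: N,N-dimethylformamide dimethyl acetal, COC(OC)N(C)C
Why: Enaminone condensation of the methyl ketone followed by acid-promoted addition of the phenol and loss of dimethylamine, the standard chromone synthesis from 2-hydroxyacetophenones.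

Step 3
Reactants: 4 6-bromo-8-methoxy-4H-chromen-4-one; 5 (4-methoxyphenyl)boronic acid
Product: 6 (2R)-6-bromo-8-methoxy-2-(4-methoxyphenyl)-2,3-dihydro-4H-chromen-4-one
Conditions: Pd(OCOCF3)2 (5 mol%), (S)-t-BuPyOx (6 mol%), NH4PF6 (30 mol%), H2O (5 equiv), 5 (2 equiv), ClCH2CH2Cl, 60 °C
Reagents that add atoms: none
Why: Catalytic asymmetric conjugate addition of an arylboronic acid to a chromone, in which the tert-butyl group of the pyridine-oxazoline ligand selects the enone face during aryl insertion and so sets C2 as R, while palladium stays divalent throughout and therefore leaves the aryl bromide alone.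

Step 4
Reactants: 6 (2R)-6-bromo-8-methoxy-2-(4-methoxyphenyl)-2,3-dihydro-4H-chromen-4-one
Product: 8 methyl (2R,3R)-5-bromo-7-methoxy-2-(4-methoxyphenyl)-2,3-dihydro-1-benzofuran-3-carboxylate, via enol ether 7 (not isolated)
Conditions: PhI(OAc)2 (1.2 equiv), conc. H2SO4 (1.5 equiv), HC(OMe)3, rt
Reagents that add atoms: trimethyl orthoformate, COC(OC)OC
Why: Under H2SO4 the orthoformate turns ketone 6 into enol ether 7, the electrophilic trivalent iodine reagent adds to C3 of 7 on the face away from the aryl group on C2, and methanol caps C4 as a dimethyl ketal. With the aryl group and the C3–I bond both equatorial, only the C4–C4a bond lies antiperiplanar to the leaving group, so C4a migrates to C3 from the rear of the departing iodobenzene and the dialkoxy-stabilised cation left at C4 loses a methyl group to become the ester. The closest known reaction is the hypervalent-iodine oxidative ring contraction of flavanones to trans-2-aryl-2,3-dihydrobenzofuran-3-carboxylates, a relative of the oxidative rearrangement of aryl ketones to arylacetic esters. The five-membered ring (O1, C2, C3, C3a, C7a) is closed not by a cyclisation but by the 1,2-shift itself: the C3–C4a bond forms inside the existing six-membered ring and C4 is pushed out as the exocyclic ester carbon. C2 is a spectator and keeps its R configuration, and the new centre C3 ends up trans to it by substrate control, because iodination is anti to the aryl group and the shift inverts C3. The step needs migration of C4a in preference to the C2 aryl group (which would lead towards an isoflavone) and to simple loss of the iodine (flavone); this is secured by the diequatorial alignment, by the ring oxygen O1 on the neighbouring carbon C8a, which makes C4a a good migrating group, and by the two ketal oxygens that stabilise the cation at C4.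

Step 5
Reactants: 9 1-(2,6-dihydroxy-4-methoxyphenyl)ethan-1-one
Product: 10 1-[2-(benzyloxy)-6-hydroxy-4-methoxyphenyl]ethan-1-one
Conditions: BnBr (1.05 equiv), K2CO3, acetone, reflux
Reagents that add atoms: benzyl bromide, BrCc1ccccc1
Why: Williamson ether synthesis that stops after one alkylation, because the second phenol is held in a hydrogen bond to the ketone and is far less nucleophilic.

Step 6
Reactants: 10 1-[2-(benzyloxy)-6-hydroxy-4-methoxyphenyl]ethan-1-one
Product: 12 5-(benzyloxy)-7-methoxy-4H-chromen-4-one, via enaminone 11 (not isolated)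
Conditions: Me2NCH(OMe)2, toluene, 100 °C; then AcOH, 100 °C
Reagents that add atoms: N,N-dimethylformamide dimethyl acetal, COC(OC)N(C)C
Why: The same enaminone condensation and acid-promoted cyclisation with loss of dimethylamine as in step 2, to which the benzyl ether is inert.

Step 7
Reactants: 12 5-(benzyloxy)-7-methoxy-4H-chromen-4-one; 5 (4-methoxyphenyl)boronic acid
Product: 13 (2S)-5-(benzyloxy)-7-methoxy-2-(4-methoxyphenyl)-2,3-dihydro-4H-chromen-4-one
Conditions: Pd(OCOCF3)2 (5 mol%), (R)-t-BuPyOx (6 mol%), NH4PF6 (30 mol%), H2O (5 equiv), 5 (2 equiv), ClCH2CH2Cl, 60 °C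
Reagents that add atoms: none
Why: The same asymmetric conjugate addition as in step 3, run with the antipodal ligand so that catalyst control sets C2 as S.

Step 8
Reactants: 13 (2S)-5-(benzyloxy)-7-methoxy-2-(4-methoxyphenyl)-2,3-dihydro-4H-chromen-4-one
Product: 15 methyl (2S,3S)-4-(benzyloxy)-6-methoxy-2-(4-methoxyphenyl)-2,3-dihydro-1-benzofuran-3-carboxylate, via enol ether 14 (not isolated)
Conditions: PhI(OAc)2 (1.2 equiv), conc. H2SO4 (1.5 equiv), HC(OMe)3, rt
Reagents that add atoms: trimethyl orthoformate, COC(OC)OC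
Why: The same hypervalent-iodine oxidative ring contraction as in step 4, in which anti iodination of enol ether 14 and the invertive shift of C4a (here further activated by the para 7-methoxy group) give the trans ester while C2 is untouched.

Step 9
Reactants: 15 methyl (2S,3S)-4-(benzyloxy)-6-methoxy-2-(4-methoxyphenyl)-2,3-dihydro-1-benzofuran-3-carboxylate
Product: 16 (2S,3S)-4-(benzyloxy)-6-methoxy-2-(4-methoxyphenyl)-2,3-dihydro-1-benzofuran-3-carboxylic acid
Conditions: Me3SnOH (5 equiv), ClCH2CH2Cl, 80 °C; then 1 M HCl wash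
Reagents that add atoms: trimethyltin hydroxide, C[Sn](C)(C)O
Why: Methyl ester hydrolysis with a neutral hydroxide donor, which avoids deprotonation at C3 and hence β-elimination of the ring oxygen, so C2 is kept.

Step 10
Reactants: 16 (2S,3S)-4-(benzyloxy)-6-methoxy-2-(4-methoxyphenyl)-2,3-dihydro-1-benzofuran-3-carboxylic acid; 8 methyl (2R,3R)-5-bromo-7-methoxy-2-(4-methoxyphenyl)-2,3-dihydro-1-benzofuran-3-carboxylate
Product: 17 methyl (2R,3R)-5-[(2S,3S)-4-(benzyloxy)-6-methoxy-2-(4-methoxyphenyl)-2,3-dihydro-1-benzofuran-3-yl]-7-methoxy-2-(4-methoxyphenyl)-2,3-dihydro-1-benzofuran-3-carboxylate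
Conditions: 16 (1.5 equiv), Cs2CO3 (0.75 equiv), Ir[dF(CF3)ppy]2(dtbbpy)PF6 (2 mol%), NiCl2(dme) (10 mol%), dtbbpy (15 mol%), DMF, blue LEDs, rt
Reagents that add atoms: none
Why: Nickel/photoredox decarboxylative arylation of a secondary benzylic acid, in which photo-oxidation of the caesium carboxylate and loss of CO2 give the C3 radical, the aryl–nickel species derived from bromide 8 captures it on the face opposite the C2 aryl group so that reductive elimination sets C3 as S (trans), and the half equivalent of Cs2CO3 only forms the carboxylate and leaves the C3' ester of 8 unenolised.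

Step 11
Reactants: 17 methyl (2R,3R)-5-[(2S,3S)-4-(benzyloxy)-6-methoxy-2-(4-methoxyphenyl)-2,3-dihydro-1-benzofuran-3-yl]-7-methoxy-2-(4-methoxyphenyl)-2,3-dihydro-1-benzofuran-3-carboxylate
Product: 18 (2R,3R)-5-[(2S,3S)-4-(benzyloxy)-6-methoxy-2-(4-methoxyphenyl)-2,3-dihydro-1-benzofuran-3-yl]-7-methoxy-2-(4-methoxyphenyl)-2,3-dihydro-1-benzofuran-3-carboxylic acid
Conditions: Me3SnOH (5 equiv), ClCH2CH2Cl, 80 °C; then 1 M HCl wash
Reagents that add atoms: trimethyltin hydroxide, C[Sn](C)(C)O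
Why: The same non-basic ester hydrolysis as in step 9, which leaves all four stereocentres and both ring oxygens in place.

Step 12
Reactants: 18 (2R,3R)-5-[(2S,3S)-4-(benzyloxy)-6-methoxy-2-(4-methoxyphenyl)-2,3-dihydro-1-benzofuran-3-yl]-7-methoxy-2-(4-methoxyphenyl)-2,3-dihydro-1-benzofuran-3-carboxylic acid; 19 1-bromo-3,5-dimethoxybenzene
Product: 20 (2S,3S)-4-(benzyloxy)-3-[(2R,3R)-3-(3,5-dimethoxyphenyl)-7-methoxy-2-(4-methoxyphenyl)-2,3-dihydro-1-benzofuran-5-yl]-6-methoxy-2-(4-methoxyphenyl)-2,3-dihydro-1-benzofuran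
Conditions: 19 (3 equiv), Cs2CO3 (1.0 equiv), Ir[dF(CF3)ppy]2(dtbbpy)PF6 (2 mol%), NiCl2(dme) (10 mol%), dtbbpy (15 mol%), DMF, blue LEDs, rt
Reagents that add atoms: none
Why: The same nickel/photoredox decarboxylative arylation, now with a simple aryl bromide in excess and no other halide in the substrate, in which the planar C3' radical is arylated anti to ring E on C2' and C3' is thereby set as R (trans).

Step 13
Reactants: 20 (2S,3S)-4-(benzyloxy)-3-[(2R,3R)-3-(3,5-dimethoxyphenyl)-7-methoxy-2-(4-methoxyphenyl)-2,3-dihydro-1-benzofuran-5-yl]-6-methoxy-2-(4-methoxyphenyl)-2,3-dihydro-1-benzofuran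
Product: 21 (2S,3S)-3-[(2R,3R)-3-(3,5-dimethoxyphenyl)-7-methoxy-2-(4-methoxyphenyl)-2,3-dihydro-1-benzofuran-5-yl]-6-methoxy-2-(4-methoxyphenyl)-2,3-dihydro-1-benzofuran-4-ol
Conditions: H2 (1 atm), Pd on carbon (10%), EtOAc/MeOH, rt
Reagents that add atoms: none
Why: Hydrogenolysis of the primary benzyl aryl ether, which is much faster than cleavage of the cyclic secondary benzylic C2–O and C2'–O bonds, as is familiar from benzyl-protected flavans.

Step 14
Reactants: 21 (2S,3S)-3-[(2R,3R)-3-(3,5-dimethoxyphenyl)-7-methoxy-2-(4-methoxyphenyl)-2,3-dihydro-1-benzofuran-5-yl]-6-methoxy-2-(4-methoxyphenyl)-2,3-dihydro-1-benzofuran-4-ol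
Product: 22 (2S,3S)-3-[(2R,3R)-3-(3,5-dimethoxyphenyl)-7-methoxy-2-(4-methoxyphenyl)-2,3-dihydro-1-benzofuran-5-yl]-6-methoxy-2-(4-methoxyphenyl)-2,3-dihydro-1-benzofuran-4-yl trifluoromethanesulfonate
Conditions: Tf2O (1.3 equiv), pyridine, CH2Cl2, 0 °C
Reagents that add atoms: trifluoromethanesulfonic anhydride, O=S(=O)(OS(=O)(=O)C(F)(F)F)C(F)(F)F
Why: O-Sulfonylation of the single free phenol, which turns C4 of ring A into a cross-coupling site without touching any stereocentre.

Step 15
Reactants: 22 (2S,3S)-3-[(2R,3R)-3-(3,5-dimethoxyphenyl)-7-methoxy-2-(4-methoxyphenyl)-2,3-dihydro-1-benzofuran-5-yl]-6-methoxy-2-(4-methoxyphenyl)-2,3-dihydro-1-benzofuran-4-yl trifluoromethanesulfonate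
Product: 23 (2S,3S)-3-[(2R,3R)-3-(3,5-dihydroxyphenyl)-7-hydroxy-2-(4-hydroxyphenyl)-2,3-dihydro-1-benzofuran-5-yl]-6-hydroxy-2-(4-hydroxyphenyl)-2,3-dihydro-1-benzofuran-4-yl trifluoromethanesulfonate
Conditions: BBr3 (12 equiv), CH2Cl2, −78 °C to rt; then MeOH, H2O
Reagents that add atoms: none
Why: Lewis-acid cleavage of the six aryl methyl ethers, to which the aryl triflate is inert, carried out before any alkene exists; if a C2–O bond ionises it should reclose to the more stable trans ring, since C3 and C3' are configurationally fixed.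

Step 16
Reactants: 23 (2S,3S)-3-[(2R,3R)-3-(3,5-dihydroxyphenyl)-7-hydroxy-2-(4-hydroxyphenyl)-2,3-dihydro-1-benzofuran-5-yl]-6-hydroxy-2-(4-hydroxyphenyl)-2,3-dihydro-1-benzofuran-4-yl trifluoromethanesulfonate
Product: 24 hexakis(tert-butyldimethylsilyl) ether of 23 (all six phenols silylated)
Conditions: TBSCl (9 equiv), imidazole (15 equiv), DMF, rt
Reagents that add atoms: tert-butyldimethylsilyl chloride, CC(C)(C)[Si](C)(C)Cl
Why: Silylation of all six phenols with imidazole as base, giving ethers that tolerate the coupling and hydrogenation ahead and can be removed without acid.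

Step 17
Reactants: 24 hexakis(tert-butyldimethylsilyl) ether of 23; 25 tert-butyl(4-ethynylphenoxy)dimethylsilane
Product: 26 heptakis(tert-butyldimethylsilyl) ether of 5-[(2R,3R)-7-hydroxy-5-[(2S,3S)-6-hydroxy-2-(4-hydroxyphenyl)-4-[(4-hydroxyphenyl)ethynyl]-2,3-dihydro-1-benzofuran-3-yl]-2-(4-hydroxyphenyl)-2,3-dihydro-1-benzofuran-3-yl]benzene-1,3-diol
Conditions: 25 (1.5 equiv), Pd(PPh3)2Cl2 (5 mol%), CuI (10 mol%), Et3N, DMF, 70 °C
Reagents that add atoms: none
Why: Sonogashira coupling of the aryl triflate with a terminal alkyne, which fixes the two-carbon bridge to ring F in a geometry-free form.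

Step 18
Reactants: 26 heptakis(tert-butyldimethylsilyl) ether of the diarylalkyne
Product: 27 heptakis(tert-butyldimethylsilyl) ether of 5-[(2R,3R)-7-hydroxy-5-[(2S,3S)-6-hydroxy-2-(4-hydroxyphenyl)-4-[(Z)-2-(4-hydroxyphenyl)ethenyl]-2,3-dihydro-1-benzofuran-3-yl]-2-(4-hydroxyphenyl)-2,3-dihydro-1-benzofuran-3-yl]benzene-1,3-diol
Conditions: H2 (1 atm), Pd on CaCO3 poisoned with Pb(OAc)2, quinoline, EtOAc, rt
Reagents that add atoms: none
Why: Syn semi-hydrogenation of the diarylalkyne on a poisoned palladium surface, which delivers both hydrogens to one face and so gives the Z-alkene, with quinoline holding back over-reduction.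

Step 19
Reactants: 27 heptakis(tert-butyldimethylsilyl) ether of the Z-stilbene
Product: 28 5-[(2R,3R)-7-hydroxy-5-[(2S,3S)-6-hydroxy-2-(4-hydroxyphenyl)-4-[(Z)-2-(4-hydroxyphenyl)ethenyl]-2,3-dihydro-1-benzofuran-3-yl]-2-(4-hydroxyphenyl)-2,3-dihydro-1-benzofuran-3-yl]benzene-1,3-diol
Conditions: n-Bu4NF (8 equiv), AcOH (8 equiv), THF, 0 °C, in the dark
Reagents that add atoms: none
Why: Fluoride cleavage of the seven aryl silyl ethers, buffered with AcOH so that no free phenoxide, acid or sensitiser is present and the Z-alkene and both trans rings should persist.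

**Compound list**

1 | 1-(2-hydroxy-3-methoxyphenyl)ethan-1-one | CC(=O)c1cccc(OC)c1O | starting material
2 | 1-(5-bromo-2-hydroxy-3-methoxyphenyl)ethan-1-one | CC(=O)c1cc(Br)cc(OC)c1O | intermediate
3 | (E)-1-(5-bromo-2-hydroxy-3-methoxyphenyl)-3-(dimethylamino)prop-2-en-1-one | CN(C)/C=C/C(=O)c1cc(Br)cc(OC)c1O | intermediate
4 | 6-bromo-8-methoxy-4H-chromen-4-one | O=c1ccoc2c(OC)cc(Br)cc12 | intermediate
5 | (4-methoxyphenyl)boronic acid | COc1ccc(cc1)B(O)O | starting material
6 | (2R)-6-bromo-8-methoxy-2-(4-methoxyphenyl)-2,3-dihydro-4H-chromen-4-one | O=C1C[C@H](c2ccc(OC)cc2)Oc2c(OC)cc(Br)cc12 | intermediate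
7 | (2R)-6-bromo-4,8-dimethoxy-2-(4-methoxyphenyl)-2H-chromene | COC1=C[C@H](c2ccc(OC)cc2)Oc2c(OC)cc(Br)cc12 | intermediate
8 | methyl (2R,3R)-5-bromo-7-methoxy-2-(4-methoxyphenyl)-2,3-dihydro-1-benzofuran-3-carboxylate | Brc1cc(OC)c2c(c1)[C@@H](C(=O)OC)[C@H](c1ccc(OC)cc1)O2 | intermediate
9 | 1-(2,6-dihydroxy-4-methoxyphenyl)ethan-1-one | CC(=O)c1c(O)cc(OC)cc1O | starting material
10 | 1-[2-(benzyloxy)-6-hydroxy-4-methoxyphenyl]ethan-1-one | CC(=O)c1c(O)cc(OC)cc1OCc1ccccc1 | intermediate
11 | (E)-1-[2-(benzyloxy)-6-hydroxy-4-methoxyphenyl]-3-(dimethylamino)prop-2-en-1-one | CN(C)/C=C/C(=O)c1c(O)cc(OC)cc1OCc1ccccc1 | intermediate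
12 | 5-(benzyloxy)-7-methoxy-4H-chromen-4-one | O=c1ccoc2cc(OC)cc(OCc3ccccc3)c12 | intermediate
13 | (2S)-5-(benzyloxy)-7-methoxy-2-(4-methoxyphenyl)-2,3-dihydro-4H-chromen-4-one | O=C1C[C@@H](c2ccc(OC)cc2)Oc2cc(OC)cc(OCc3ccccc3)c12 | intermediate
14 | (2S)-5-(benzyloxy)-4,7-dimethoxy-2-(4-methoxyphenyl)-2H-chromene | COC1=C[C@@H](c2ccc(OC)cc2)Oc2cc(OC)cc(OCc3ccccc3)c12 | intermediate
15 | methyl (2S,3S)-4-(benzyloxy)-6-methoxy-2-(4-methoxyphenyl)-2,3-dihydro-1-benzofuran-3-carboxylate | c1ccccc1COc1cc(OC)cc2c1[C@H](C(=O)OC)[C@@H](c1ccc(OC)cc1)O2 | intermediate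
16 | (2S,3S)-4-(benzyloxy)-6-methoxy-2-(4-methoxyphenyl)-2,3-dihydro-1-benzofuran-3-carboxylic acid | c1ccccc1COc1cc(OC)cc2c1[C@H](C(=O)O)[C@@H](c1ccc(OC)cc1)O2 | intermediate
17 | methyl (2R,3R)-5-[(2S,3S)-4-(benzyloxy)-6-methoxy-2-(4-methoxyphenyl)-2,3-dihydro-1-benzofuran-3-yl]-7-methoxy-2-(4-methoxyphenyl)-2,3-dihydro-1-benzofuran-3-carboxylate | c1ccccc1COc1cc(OC)cc2c1[C@H](c1cc(OC)c3c(c1)[C@@H](C(=O)OC)[C@H](c1ccc(OC)cc1)O3)[C@@H](c1ccc(OC)cc1)O2 | intermediate
18 | (2R,3R)-5-[(2S,3S)-4-(benzyloxy)-6-methoxy-2-(4-methoxyphenyl)-2,3-dihydro-1-benzofuran-3-yl]-7-methoxy-2-(4-methoxyphenyl)-2,3-dihydro-1-benzofuran-3-carboxylic acid | c1ccccc1COc1cc(OC)cc2c1[C@H](c1cc(OC)c3c(c1)[C@@H](C(=O)O)[C@H](c1ccc(OC)cc1)O3)[C@@H](c1ccc(OC)cc1)O2 | intermediate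
19 | 1-bromo-3,5-dimethoxybenzene | COc1cc(Br)cc(OC)c1 | starting material
20 | (2S,3S)-4-(benzyloxy)-3-[(2R,3R)-3-(3,5-dimethoxyphenyl)-7-methoxy-2-(4-methoxyphenyl)-2,3-dihydro-1-benzofuran-5-yl]-6-methoxy-2-(4-methoxyphenyl)-2,3-dihydro-1-benzofuran | c1ccccc1COc1cc(OC)cc2c1[C@H](c1cc(OC)c3c(c1)[C@@H](c1cc(OC)cc(OC)c1)[C@H](c1ccc(OC)cc1)O3)[C@@H](c1ccc(OC)cc1)O2 | intermediate
21 | (2S,3S)-3-[(2R,3R)-3-(3,5-dimethoxyphenyl)-7-methoxy-2-(4-methoxyphenyl)-2,3-dihydro-1-benzofuran-5-yl]-6-methoxy-2-(4-methoxyphenyl)-2,3-dihydro-1-benzofuran-4-ol | Oc1cc(OC)cc2c1[C@H](c1cc(OC)c3c(c1)[C@@H](c1cc(OC)cc(OC)c1)[C@H](c1ccc(OC)cc1)O3)[C@@H](c1ccc(OC)cc1)O2 | intermediate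
22 | (2S,3S)-3-[(2R,3R)-3-(3,5-dimethoxyphenyl)-7-methoxy-2-(4-methoxyphenyl)-2,3-dihydro-1-benzofuran-5-yl]-6-methoxy-2-(4-methoxyphenyl)-2,3-dihydro-1-benzofuran-4-yl trifluoromethanesulfonate | O=S(=O)(Oc1cc(OC)cc2c1[C@H](c1cc(OC)c3c(c1)[C@@H](c1cc(OC)cc(OC)c1)[C@H](c1ccc(OC)cc1)O3)[C@@H](c1ccc(OC)cc1)O2)C(F)(F)F | intermediate
23 | (2S,3S)-3-[(2R,3R)-3-(3,5-dihydroxyphenyl)-7-hydroxy-2-(4-hydroxyphenyl)-2,3-dihydro-1-benzofuran-5-yl]-6-hydroxy-2-(4-hydroxyphenyl)-2,3-dihydro-1-benzofuran-4-yl trifluoromethanesulfonate | O=S(=O)(Oc1cc(O)cc2c1[C@H](c1cc(O)c3c(c1)[C@@H](c1cc(O)cc(O)c1)[C@H](c1ccc(O)cc1)O3)[C@@H](c1ccc(O)cc1)O2)C(F)(F)F | intermediate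
24 | hexakis(tert-butyldimethylsilyl) ether of 23 | O=S(=O)(Oc1cc(O[Si](C)(C)C(C)(C)C)cc2c1[C@H](c1cc(O[Si](C)(C)C(C)(C)C)c3c(c1)[C@@H](c1cc(O[Si](C)(C)C(C)(C)C)cc(O[Si](C)(C)C(C)(C)C)c1)[C@H](c1ccc(O[Si](C)(C)C(C)(C)C)cc1)O3)[C@@H](c1ccc(O[Si](C)(C)C(C)(C)C)cc1)O2)C(F)(F)F | intermediate
25 | tert-butyl(4-ethynylphenoxy)dimethylsilane | C#Cc1ccc(O[Si](C)(C)C(C)(C)C)cc1 | starting material
26 | heptakis(tert-butyldimethylsilyl) ether of the diarylalkyne analogue of 28 (C≡C in place of the Z-alkene) | CC(C)(C)[Si](C)(C)Oc1ccc(C#Cc2cc(O[Si](C)(C)C(C)(C)C)cc3c2[C@H](c2cc(O[Si](C)(C)C(C)(C)C)c4c(c2)[C@@H](c2cc(O[Si](C)(C)C(C)(C)C)cc(O[Si](C)(C)C(C)(C)C)c2)[C@H](c2ccc(O[Si](C)(C)C(C)(C)C)cc2)O4)[C@@H](c2ccc(O[Si](C)(C)C(C)(C)C)cc2)O3)cc1 | intermediate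
27 | heptakis(tert-butyldimethylsilyl) ether of 28 | CC(C)(C)[Si](C)(C)Oc1ccc(/C=C\c2cc(O[Si](C)(C)C(C)(C)C)cc3c2[C@H](c2cc(O[Si](C)(C)C(C)(C)C)c4c(c2)[C@@H](c2cc(O[Si](C)(C)C(C)(C)C)cc(O[Si](C)(C)C(C)(C)C)c2)[C@H](c2ccc(O[Si](C)(C)C(C)(C)C)cc2)O4)[C@@H](c2ccc(O[Si](C)(C)C(C)(C)C)cc2)O3)cc1 | intermediate
28 | 5-[(2R,3R)-7-hydroxy-5-[(2S,3S)-6-hydroxy-2-(4-hydroxyphenyl)-4-[(Z)-2-(4-hydroxyphenyl)ethenyl]-2,3-dihydro-1-benzofuran-3-yl]-2-(4-hydroxyphenyl)-2,3-dihydro-1-benzofuran-3-yl]benzene-1,3-diol | Oc1ccc(/C=C\c2cc(O)cc3c2[C@H](c2cc(O)c4c(c2)[C@@H](c2cc(O)cc(O)c2)[C@H](c2ccc(O)cc2)O4)[C@@H](c2ccc(O)cc2)O3)cc1 | target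

**Count and risks**

Total step count: 19. Longest linear sequence: 15 steps (from 9 through steps 5–19); the other branch (from 1 through steps 1–4 and 10–19) has 14.

Most likely to fail, in this order:

1. Step 10 (fragment union). The C3 radical is flanked by the C2 aryl group and the benzyloxy group on C4, so capture by nickel may be slower than hydrogen abstraction or dimerisation, facial selectivity may erode, and the ester of 8 may open by β-elimination if base is in excess. The fallback sets out from acid 16 and bromide 8 and returns at 17. Acid 16 is condensed with N-hydroxyphthalimide (N,N'-diisopropylcarbodiimide, DMAP, CH2Cl2, rt) to the redox-active ester 1,3-dioxoisoindolin-2-yl (2S,3S)-4-(benzyloxy)-6-methoxy-2-(4-methoxyphenyl)-2,3-dihydro-1-benzofuran-3-carboxylate F4. Bromide 8 is converted by copper-catalysed halogen exchange (CuI, NaI, N,N'-dimethylethane-1,2-diamine, dioxane, 110 °C) into methyl (2R,3R)-5-iodo-7-methoxy-2-(4-methoxyphenyl)-2,3-dihydro-1-benzofuran-3-carboxylate F5. The two are then joined by nickel-catalysed reductive cross-electrophile coupling (NiBr2(dme), dtbbpy, Zn, DMA, rt), a thermal, base-free and light-free decarboxylative arylation in which the same anti capture of the C3 radical should give 17.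

2. Step 4 (key step). The aryl group on C2 may migrate in place of C4a (leading towards an isoflavone), the iodine may simply be lost (flavone or C3 methoxylation), and the acid may reversibly open the pyranone and erode C2. The fallback sets out from flavanone 6 and returns at 8, keeping the same ring contraction but achieving it through a carbene. Deprotonation at −78 °C and acylation (LiN(SiMe3)2, CF3CO2CH2CF3, THF) should give (2R)-6-bromo-8-methoxy-2-(4-methoxyphenyl)-3-(2,2,2-trifluoroacetyl)-2,3-dihydro-4H-chromen-4-one F1. Deacylative diazo transfer (MsN3, Et3N, MeCN) should give (2S)-6-bromo-3-diazo-8-methoxy-2-(4-methoxyphenyl)-2,3-dihydro-4H-chromen-4-one F2 (same spatial arrangement at C2; only the descriptor changes). Photochemical Wolff rearrangement in methanol (365 nm) moves C4a to C3 and traps the ketene as methyl (2R)-5-bromo-7-methoxy-2-(4-methoxyphenyl)-2,3-dihydro-1-benzofuran-3-carboxylate F3, a mixture of C3 epimers. Brief equilibration with catalytic NaOMe in MeOH at 0 °C should converge this mixture on the trans ester 8.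

3. Step 18 (semi-hydrogenation). The crowded, heavily silylated diarylalkyne may stall or be over-reduced to the saturated bridge, and some Z to E leakage is possible on the catalyst. The fallback sets out from triflate 24 and alkyne 25 and returns at 27, bypassing alkyne 26. Rhodium-catalysed trans-hydroboration of 25 ([Rh(cod)Cl]2, P(i-Pr)3, Et3N, pinacolborane, cyclohexane, rt) should give tert-butyldimethyl{4-[(Z)-2-(4,4,5,5-tetramethyl-1,3,2-dioxaborolan-2-yl)ethenyl]phenoxy}silane F6. Stereoretentive Suzuki–Miyaura coupling of F6 with 24 (Pd(PPh3)4, K3PO4, dioxane/H2O, 60 °C) should then install the Z-styryl group directly.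

**Further compounds**

F1 | step 4 | (2R)-6-bromo-8-methoxy-2-(4-methoxyphenyl)-3-(2,2,2-trifluoroacetyl)-2,3-dihydro-4H-chromen-4-one | O=C1C(C(=O)C(F)(F)F)[C@H](c2ccc(OC)cc2)Oc2c(OC)cc(Br)cc12
F2 | step 4 | (2S)-6-bromo-3-diazo-8-methoxy-2-(4-methoxyphenyl)-2,3-dihydro-4H-chromen-4-one | O=C1C(=[N+]=[N-])[C@H](c2ccc(OC)cc2)Oc2c(OC)cc(Br)cc12
F3 | step 4 | methyl (2R)-5-bromo-7-methoxy-2-(4-methoxyphenyl)-2,3-dihydro-1-benzofuran-3-carboxylate (both C3 epimers) | Brc1cc(OC)c2c(c1)C(C(=O)OC)[C@H](c1ccc(OC)cc1)O2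
F4 | step 10 | 1,3-dioxoisoindolin-2-yl (2S,3S)-4-(benzyloxy)-6-methoxy-2-(4-methoxyphenyl)-2,3-dihydro-1-benzofuran-3-carboxylate | c1ccccc1COc1cc(OC)cc2c1[C@H](C(=O)ON1C(=O)c3ccccc3C1=O)[C@@H](c1ccc(OC)cc1)O2
F5 | step 10 | methyl (2R,3R)-5-iodo-7-methoxy-2-(4-methoxyphenyl)-2,3-dihydro-1-benzofuran-3-carboxylate | Ic1cc(OC)c2c(c1)[C@@H](C(=O)OC)[C@H](c1ccc(OC)cc1)O2
F6 | step 18 | tert-butyldimethyl{4-[(Z)-2-(4,4,5,5-tetramethyl-1,3,2-dioxaborolan-2-yl)ethenyl]phenoxy}silane | CC(C)(C)[Si](C)(C)Oc1ccc(/C=C\B2OC(C)(C)C(C)(C)O2)cc1
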